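**Strategy.** With the carbons numbered from the carboxyl group (C1), the oxygen-bearing run C3–C10 is treated as a cyclooctane by adding a temporary C3–C10 bond; its oxygens on C3, C6, C7 and C10 then map onto the two oxiranes of syn-cycloocta-1,5-diene diepoxide. Acid hydration of this meso diepoxide opens one oxirane with water and lets the new hydroxyl open the other across the ring, which in one operation closes the oxolane ring (C7–O–C10) and leaves carbinols at C3 and C6. The precursor is the achiral syn-diepoxide; enzymatic desymmetrisation, Baeyer–Villiger scission of C3–C10, C10 allylation and a late peroxide ring closure complete the route.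

Key step: step 2

Remark: atom labels C1 to C24 are those of the target, counted from the carboxyl carbon; 3 is racemic and 15 an E/Z mixture (one isomer drawn), and both converge in the following operation.

Assumption: the lipase obeys the usual preference for the (R)-configured secondary carbinol; acylation of diol 4 would then esterify the hydroxyl that has to become the C3 ketone, so hydrolysis of diacetate 5, which frees that same carbinol, is the mode used.

Step 1
Reactants: 1 cycloocta-1,5-diene
Product: 2 syn-1,2:5,6-diepoxycyclooctane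
Conditions: mCPBA (2.2 equiv), CH2Cl2, 0 °C → rt
Reagents that add atoms: meta-chloroperoxybenzoic acid, O=C(OO)c1cccc(Cl)c1
Why: Prilezhaev epoxidation of both cis alkenes; the tub-shaped ring exposes the same outer face of both alkenes, so the second oxygen should be delivered syn to the first and the meso syn-diepoxide (also an article of commerce) should predominate, the minor anti isomer being removed by distillation or chromatography.

Step 2
Reactants: 2 syn-1,2:5,6-diepoxycyclooctane
Product: 4 meso-(1R,2R,5S,6S)-9-oxabicyclo[4.2.1]nonane-2,5-diol, via epoxy diol 3 (not isolated)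
Conditions: H2SO4 (0.05 M), H2O/THF (1:1), 25–40 °C
Reagents that add atoms: water, O
Why: Under acid catalysis water opens one protonated oxirane with inversion to give the trans-diol epoxide 3, and the water-derived hydroxyl, the only one lying on the face opposite the second oxirane oxygen, then attacks the nearer carbon of that oxirane with inversion, so that the ether bridge C7–O–C10 forms and the two original oxirane oxygens remain as the C3 and C6 hydroxyls. The closest known reaction type is the acid-mediated transannular O-heterocyclisation of medium-ring epoxides, which is documented for this diepoxide. The oxolane ring closes in a 5-exo-tet mode, whereas 6-endo attack at the farther carbon would give the isomeric 9-oxabicyclo[3.3.1]nonane-2,6-diol. All four stereocentres are controlled by the substrate: C7 and C10 are inverted by backside attack and C3 and C6 keep the oxirane configuration, which places each hydroxyl trans to the neighbouring ether C–O bond (threo at C6/C7) and keeps the product meso. The step needs attack at the nearer carbon and ring closure before a second water molecule intervenes; the shorter transannular reach across the eight-membered ring and the high effective molarity of the internal hydroxyl should secure both, and the [3.3.1] isomer is removed by crystallisation or chromatography.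

Step 3
Reactants: 4 meso-(1R,2R,5S,6S)-9-oxabicyclo[4.2.1]nonane-2,5-diol
Product: 5 meso-(1R,2R,5S,6S)-9-oxabicyclo[4.2.1]nonane-2,5-diyl diacetate
Conditions: Ac2O (3 equiv), pyridine, DMAP (cat), CH2Cl2, rt
Reagents that add atoms: acetic anhydride, CC(=O)OC(C)=O
Why: DMAP-catalysed O-acylation of both secondary hydroxyls, which touches no stereocentre and supplies the meso diester that a hydrolase can desymmetrise.

Step 4
Reactants: 5 meso-(1R,2R,5S,6S)-9-oxabicyclo[4.2.1]nonane-2,5-diyl diacetate
Product: 6 (1S,2S,5R,6R)-5-hydroxy-9-oxabicyclo[4.2.1]nonan-2-yl acetate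
Conditions: Candida antarctica lipase B (immobilised), NaH2PO4/Na2HPO4 buffer (0.1 M, pH 7.0), MTBE (10 vol %), 30 °C, stopped when one equivalent of acid is released
Reagents that add atoms: none
Why: enantiotopic-group-selective enzymatic hydrolysis (desymmetrisation of a meso diacetate); the hydrolase should cleave only the ester on the (R)-configured carbinol carbon, which frees the future C3 hydroxyl, leaves the acetate as protecting group on the future C6 oxygen and thereby fixes the absolute configuration of C6 and C7.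

Step 5
Reactants: 6 (1S,2S,5R,6R)-5-hydroxy-9-oxabicyclo[4.2.1]nonan-2-yl acetate
Product: 7 (1S,2S,6R)-5-oxo-9-oxabicyclo[4.2.1]nonan-2-yl acetate
Conditions: Dess–Martin periodinane (1.3 equiv), CH2Cl2, rt
Reagents that add atoms: none
Why: Dess–Martin oxidation of the secondary alcohol to the C3 ketone; the acetate and the ether are inert and the neighbouring stereocentre C10 is a bridgehead that cannot epimerise.

Step 6
Reactants: 7 (1S,2S,6R)-5-oxo-9-oxabicyclo[4.2.1]nonan-2-yl acetate
Product: 8 (1S,6S,7S)-3-oxo-2,10-dioxabicyclo[5.2.1]decan-6-yl acetate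
Conditions: mCPBA (1.5 equiv), CH2Cl2, 0 °C → rt
Reagents that add atoms: meta-chloroperoxybenzoic acid, O=C(OO)c1cccc(Cl)c1
Why: Baeyer–Villiger oxidation in which the more substituted, oxygen-bearing bridgehead carbon C10 migrates with retention in preference to the C4 methylene, so that the temporary C3–C10 bond is cut, C3 becomes a carboxyl carbon and C10 an acyloxy acetal.

Step 7
Reactants: 8 (1S,6S,7S)-3-oxo-2,10-dioxabicyclo[5.2.1]decan-6-yl acetate; 9 allyltrimethylsilane
Product: 11 (4S)-4-acetoxy-4-[(2S,5S)-5-(prop-2-en-1-yl)oxolan-2-yl]butanoic acid, via trimethylsilyl ester 10 (not isolated)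
Conditions: 9 (3 equiv), TMSOTf (0.2 equiv), CH2Cl2, −78 °C; then H2O
Reagents that add atoms: none
Why: Hosomi–Sakurai C-allylation of the cyclic oxocarbenium ion formed by Lewis-acid ionisation of the acyloxy acetal; the departing carboxylate is tethered to the C7 side chain and therefore leaves from, and shields, the face cis to that chain, so the allylsilane should add from the opposite face and set C10 trans to C7, while the silyl group passes to the carboxylate and is lost on aqueous work-up.

Step 8
Reactants: 11 (4S)-4-acetoxy-4-[(2S,5S)-5-(prop-2-en-1-yl)oxolan-2-yl]butanoic acid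
Product: 13 (5S)-5-[(2S,5S)-5-(prop-2-en-1-yl)oxolan-2-yl]oxolan-2-one, via hydroxy acid 12 (not isolated)
Conditions: LiOH (3 equiv), THF/H2O, rt; then 1 M HCl to pH 2; TsOH (cat), CH2Cl2, rt
Reagents that add atoms: none
Why: saponification of the acetate followed by acid-catalysed γ-lactonisation (intramolecular esterification to a five-membered ring), which masks the C6 oxygen and the C3 carboxyl in one group without touching a stereocentre.

Step 9
Reactants: 13 (5S)-5-[(2S,5S)-5-(prop-2-en-1-yl)oxolan-2-yl]oxolan-2-one; 14 6-bromohex-1-ene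
Product: 15 (5S)-5-[(2S,5S)-5-(7-bromohept-2-en-1-yl)oxolan-2-yl]oxolan-2-one
Conditions: 14 (4 equiv), second-generation Grubbs catalyst RuCl2(=CHPh)(PCy3)(H2IMes) (3 mol %), CH2Cl2, 40 °C
Reagents that add atoms: none
Why: olefin cross-metathesis between two unhindered terminal alkenes, driven by loss of ethene and by the excess of the cheap bromoalkene; the geometry of the new C12=C13 bond does not matter because it is saturated in the next step.

Step 10
Reactants: 15 (5S)-5-[(2S,5S)-5-(7-bromohept-2-en-1-yl)oxolan-2-yl]oxolan-2-one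
Product: 16 (5S)-5-[(2S,5R)-5-(7-bromoheptyl)oxolan-2-yl]oxolan-2-one
Conditions: H2 (1 atm), PtO2 (5 mol %), EtOAc, rt
Reagents that add atoms: none
Why: heterogeneous catalytic hydrogenation of the disubstituted alkene, under which the primary bromide, the lactone and the ether should survive (the change of the C10 descriptor is only a change of substituent priority).

Step 11
Reactants: 16 (5S)-5-[(2S,5R)-5-(7-bromoheptyl)oxolan-2-yl]oxolan-2-one
Product: 17 {7-[(2R,5S)-5-[(2S)-5-oxooxolan-2-yl]oxolan-2-yl]heptyl}triphenylphosphonium bromide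
Conditions: PPh3 (1.5 equiv), MeCN, reflux
Reagents that add atoms: triphenylphosphine, c1ccc(cc1)P(c1ccccc1)c1ccccc1
Why: SN2 quaternisation of triphenylphosphine by the primary bromide, the standard entry to a Wittig salt; no stereocentre is involved.

Step 12
Reactants: 18 pent-4-enal; 19 (triphenylphosphoranylidene)acetaldehyde
Product: 20 (2E)-hepta-2,6-dienal
Conditions: toluene, 80 °C, 18 in slight excess
Reagents that add atoms: none
Why: Wittig two-carbon homologation with a stabilised formyl ylide, which should give the (E)-enal through the thermodynamically preferred oxaphosphetane; the slight excess of 18 suppresses a second homologation.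

Step 13
Reactants: 17 {7-[(2R,5S)-5-[(2S)-5-oxooxolan-2-yl]oxolan-2-yl]heptyl}triphenylphosphonium bromide; 20 (2E)-hepta-2,6-dienal
Product: 22 (5S)-5-[(2S,5R)-5-[(7Z,9E)-tetradeca-7,9,13-trien-1-yl]oxolan-2-yl]oxolan-2-one, via phosphorus ylide 21 (not isolated)
Conditions: NaN(SiMe3)2 (1.0 equiv), THF, −78 °C; then 20, −78 → 0 °C
Reagents that add atoms: none
Why: salt-free Wittig olefination of a non-stabilised ylide with an enal, which should give the new C17=C18 bond with Z geometry by kinetically controlled oxaphosphetane formation while the (E)-C19=C20 bond comes unchanged from 20; the lactone is spared because the phosphonium salt is the stronger acid and the aldehyde the better electrophile.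

Step 14
Reactants: 22 (5S)-5-[(2S,5R)-5-[(7Z,9E)-tetradeca-7,9,13-trien-1-yl]oxolan-2-yl]oxolan-2-one
Product: 23 (5S)-5-[(2S,5R)-5-[(7Z,9E)-tetradeca-7,9,13-trien-1-yl]oxolan-2-yl]oxolan-2-ol
Conditions: i-Bu2AlH (1.1 equiv), CH2Cl2, −78 °C; aq KNaC4H4O6 work-up
Reagents that add atoms: none
Why: partial hydride reduction of the γ-lactone, which stops at the lactol because the tetrahedral aluminate is stable at low temperature; the alkenes are inert and the anomeric centre need not be controlled.

Step 15
Reactants: 23 (5S)-5-[(2S,5R)-5-[(7Z,9E)-tetradeca-7,9,13-trien-1-yl]oxolan-2-yl]oxolan-2-ol; 24 methyl (triphenylphosphoranylidene)acetate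
Product: 25 methyl (2E,6S)-6-hydroxy-6-[(2S,5R)-5-[(7Z,9E)-tetradeca-7,9,13-trien-1-yl]oxolan-2-yl]hex-2-enoate
Conditions: toluene, 60 °C
Reagents that add atoms: none
Why: Wittig olefination of the hydroxy aldehyde in equilibrium with the lactol; the stabilised ylide gives the (2E)-enoate, the C6 hydroxyl is set free, and the neutral medium should keep this hydroxyl from adding to the new enoate.

Step 16
Reactants: 25 methyl (2E,6S)-6-hydroxy-6-[(2S,5R)-5-[(7Z,9E)-tetradeca-7,9,13-trien-1-yl]oxolan-2-yl]hex-2-enoate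
Product: 26 methyl (2E,6S)-6-[(2S,5R)-5-[(7Z,9E)-tetradeca-7,9,13-trien-1-yl]oxolan-2-yl]-6-(trifluoromethanesulfonyloxy)hex-2-enoate
Conditions: Tf2O (1.2 equiv), 2,6-lutidine (2 equiv), CH2Cl2, −78 °C; used at once
Reagents that add atoms: trifluoromethanesulfonic anhydride, O=S(=O)(OS(=O)(=O)C(F)(F)F)C(F)(F)F
Why: O-sulfonylation of the secondary alcohol, which activates C6 with retention; the β-oxygen of the oxolane retards ionisation, so the triflate should persist at low temperature long enough to be used.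

Step 17
Reactants: 26 methyl (2E,6S)-6-[(2S,5R)-5-[(7Z,9E)-tetradeca-7,9,13-trien-1-yl]oxolan-2-yl]-6-(trifluoromethanesulfonyloxy)hex-2-enoate
Product: 28 methyl 2-[(3R,6R)-6-[(2S,5R)-5-[(7Z,9E)-tetradeca-7,9,13-trien-1-yl]oxolan-2-yl]-1,2-dioxan-3-yl]acetate, via hydroperoxide 27 (not isolated)
Conditions: H2O2 (50 % aq, 20 equiv), KOH (1.5 equiv), MeOH/THF, −20 → 0 °C
Reagents that add atoms: hydrogen peroxide, OO
Why: SN2 displacement of the secondary sulfonate by hydroperoxide anion, which inverts C6 to the required 6R configuration, followed in the same flask by 6-exo-trig conjugate addition (oxa-Michael) of the peroxide anion to the (E)-enoate through a chair transition state with the oxolanyl group and the ester arm both equatorial, which should place the new C3 centre trans to C6 (3R).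

Step 18
Reactants: 28 methyl 2-[(3R,6R)-6-[(2S,5R)-5-[(7Z,9E)-tetradeca-7,9,13-trien-1-yl]oxolan-2-yl]-1,2-dioxan-3-yl]acetate
Product: 29 2-[(3R,6R)-6-[(2S,5R)-5-[(7Z,9E)-tetradeca-7,9,13-trien-1-yl]oxolan-2-yl]-1,2-dioxan-3-yl]acetic acid
Conditions: LiOH (3 equiv), THF/H2O, 0 °C; then 1 M HCl to pH 3
Reagents that add atoms: lithium hydroxide, [Li+].[OH-]
Why: saponification of the methyl ester; the dialkyl peroxide, the diene and all four stereocentres should tolerate brief exposure to cold hydroxide.

**Compound list**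

1 | cycloocta-1,5-diene | C1/C=C\CC/C=C\C1 | starting material
2 | syn-1,2:5,6-diepoxycyclooctane (meso, both oxirane oxygens on one face) | C1C[C@H]2O[C@H]2CC[C@H]3O[C@@H]13 | intermediate
3 | rac-trans-5,6-epoxycyclooctane-1,2-diol (water-derived hydroxyl anti to the oxirane oxygen; one enantiomer drawn) | C1C[C@@H](O)[C@H](O)CC[C@H]2O[C@@H]12 | intermediate
4 | meso-(1R,2R,5S,6S)-9-oxabicyclo[4.2.1]nonane-2,5-diol (each hydroxyl trans to the adjacent bridge C–O bond) | O[C@H]1CC[C@@H](O)[C@H]2CC[C@@H]1O2 | intermediate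
5 | meso-(1R,2R,5S,6S)-9-oxabicyclo[4.2.1]nonane-2,5-diyl diacetate | CC(=O)O[C@H]1CC[C@@H](OC(C)=O)[C@H]2CC[C@@H]1O2 | intermediate
6 | (1S,2S,5R,6R)-5-hydroxy-9-oxabicyclo[4.2.1]nonan-2-yl acetate (acetate on future C6, hydroxyl on future C3) | CC(=O)O[C@H]1CC[C@@H](O)[C@H]2CC[C@@H]1O2 | intermediate
7 | (1S,2S,6R)-5-oxo-9-oxabicyclo[4.2.1]nonan-2-yl acetate | CC(=O)O[C@H]1CCC(=O)[C@H]2CC[C@@H]1O2 | intermediate
8 | (1S,6S,7S)-3-oxo-2,10-dioxabicyclo[5.2.1]decan-6-yl acetate | CC(=O)O[C@H]1CCC(=O)O[C@H]2CC[C@@H]1O2 | intermediate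
9 | allyltrimethylsilane | C=CC[Si](C)(C)C | starting material
10 | trimethylsilyl (4S)-4-acetoxy-4-[(2S,5S)-5-(prop-2-en-1-yl)oxolan-2-yl]butanoate | C=CC[C@@H]1CC[C@@H]([C@@H](OC(C)=O)CCC(=O)O[Si](C)(C)C)O1 | intermediate
11 | (4S)-4-acetoxy-4-[(2S,5S)-5-(prop-2-en-1-yl)oxolan-2-yl]butanoic acid | C=CC[C@@H]1CC[C@@H]([C@@H](OC(C)=O)CCC(=O)O)O1 | intermediate
12 | (4S)-4-hydroxy-4-[(2S,5S)-5-(prop-2-en-1-yl)oxolan-2-yl]butanoic acid | C=CC[C@@H]1CC[C@@H]([C@@H](O)CCC(=O)O)O1 | intermediate
13 | (5S)-5-[(2S,5S)-5-(prop-2-en-1-yl)oxolan-2-yl]oxolan-2-one | C=CC[C@@H]1CC[C@@H]([C@@H]2CCC(=O)O2)O1 | intermediate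
14 | 6-bromohex-1-ene | C=CCCCCBr | starting material
15 | (5S)-5-[(2S,5S)-5-(7-bromohept-2-en-1-yl)oxolan-2-yl]oxolan-2-one (E/Z mixture, E drawn) | BrCCCC/C=C/C[C@@H]1CC[C@@H]([C@@H]2CCC(=O)O2)O1 | intermediate
16 | (5S)-5-[(2S,5R)-5-(7-bromoheptyl)oxolan-2-yl]oxolan-2-one | BrCCCCCCC[C@@H]1CC[C@@H]([C@@H]2CCC(=O)O2)O1 | intermediate
17 | {7-[(2R,5S)-5-[(2S)-5-oxooxolan-2-yl]oxolan-2-yl]heptyl}triphenylphosphonium bromide | c1ccccc1[P+](c1ccccc1)(c1ccccc1)CCCCCCC[C@@H]1CC[C@@H]([C@@H]2CCC(=O)O2)O1.[Br-] | intermediate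
18 | pent-4-enal | C=CCCC=O | starting material
19 | (triphenylphosphoranylidene)acetaldehyde | O=CC=P(c1ccccc1)(c1ccccc1)c1ccccc1 | starting material
20 | (2E)-hepta-2,6-dienal | C=CCC/C=C/C=O | intermediate
21 | phosphorus ylide derived from 17 | c1ccccc1P(c1ccccc1)(c1ccccc1)=CCCCCCC[C@@H]1CC[C@@H]([C@@H]2CCC(=O)O2)O1 | intermediate
22 | (5S)-5-[(2S,5R)-5-[(7Z,9E)-tetradeca-7,9,13-trien-1-yl]oxolan-2-yl]oxolan-2-one | C=CCC/C=C/C=C\CCCCCC[C@@H]1CC[C@@H]([C@@H]2CCC(=O)O2)O1 | intermediate
23 | (5S)-5-[(2S,5R)-5-[(7Z,9E)-tetradeca-7,9,13-trien-1-yl]oxolan-2-yl]oxolan-2-ol (anomer mixture) | C=CCC/C=C/C=C\CCCCCC[C@@H]1CC[C@@H]([C@@H]2CCC(O)O2)O1 | intermediate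
24 | methyl (triphenylphosphoranylidene)acetate | COC(=O)C=P(c1ccccc1)(c1ccccc1)c1ccccc1 | starting material
25 | methyl (2E,6S)-6-hydroxy-6-[(2S,5R)-5-[(7Z,9E)-tetradeca-7,9,13-trien-1-yl]oxolan-2-yl]hex-2-enoate | C=CCC/C=C/C=C\CCCCCC[C@@H]1CC[C@@H]([C@@H](O)CC/C=C/C(=O)OC)O1 | intermediate
26 | methyl (2E,6S)-6-[(2S,5R)-5-[(7Z,9E)-tetradeca-7,9,13-trien-1-yl]oxolan-2-yl]-6-(trifluoromethanesulfonyloxy)hex-2-enoate | C=CCC/C=C/C=C\CCCCCC[C@@H]1CC[C@@H]([C@@H](OS(=O)(=O)C(F)(F)F)CC/C=C/C(=O)OC)O1 | intermediate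
27 | methyl (2E,6R)-6-hydroperoxy-6-[(2S,5R)-5-[(7Z,9E)-tetradeca-7,9,13-trien-1-yl]oxolan-2-yl]hex-2-enoate | C=CCC/C=C/C=C\CCCCCC[C@@H]1CC[C@@H]([C@H](OO)CC/C=C/C(=O)OC)O1 | intermediate
28 | methyl 2-[(3R,6R)-6-[(2S,5R)-5-[(7Z,9E)-tetradeca-7,9,13-trien-1-yl]oxolan-2-yl]-1,2-dioxan-3-yl]acetate | C=CCC/C=C/C=C\CCCCCC[C@@H]1CC[C@@H]([C@H]2CC[C@H](CC(=O)OC)OO2)O1 | intermediate
29 | 2-[(3R,6R)-6-[(2S,5R)-5-[(7Z,9E)-tetradeca-7,9,13-trien-1-yl]oxolan-2-yl]-1,2-dioxan-3-yl]acetic acid | C=CCC/C=C/C=C\CCCCCC[C@@H]1CC[C@@H]([C@H]2CC[C@H](CC(=O)O)OO2)O1 | target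

**Step count.** Total: 18 steps. Longest linear sequence: 17 steps (steps 1–11 and 13–18); step 12 is a one-step side branch.

**Steps most likely to fail**

Step 17. Substitution at the hindered, β-oxygenated secondary carbon may be outpaced by attack of hydroperoxide on sulfur or on the enoate, or by participation of the oxolane oxygen with loss of clean inversion, and the aqueous base may degrade the peroxide once it has formed. The fallback sets out from 26 and comes back at 27 and then 28. The triflate 26 is treated with 2-methoxypropan-2-yl hydroperoxide (made by ozonolysis of 2,3-dimethylbut-2-ene in methanol) and CsOH·H2O in DMF at 0 °C. This monoprotected peroxide nucleophile can neither cyclise nor carry free hydrogen peroxide to the enoate, and should give with inversion methyl (2E,6R)-6-[(2-methoxypropan-2-yl)peroxy]-6-[(2S,5R)-5-[(7Z,9E)-tetradeca-7,9,13-trien-1-yl]oxolan-2-yl]hex-2-enoate F1. Aqueous acetic acid in THF then releases hydroperoxide 27, which is isolated in this variant, and diethylamine in 2,2,2-trifluoroethanol closes the dioxane to 28 under non-aqueous, weakly basic conditions.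

Step 4. The hydrolase may discriminate the two enantiotopic acetates poorly or in the reverse sense. The fallback sets out from 4 and comes back at 13. Diol 4 is monoacylated with (1S)-camphanic chloride (pyridine, DMAP, CH2Cl2, 0 °C), and the two diastereomeric monoesters are separated by chromatography or crystallisation and assigned by crystallography. The one esterified on the future C6 oxygen, (1S,2S,5R,6R)-5-hydroxy-9-oxabicyclo[4.2.1]nonan-2-yl (1S,4R)-camphanate F2, is carried through the chemistry of steps 5 to 7. Dess–Martin oxidation gives (1S,2S,6R)-5-oxo-9-oxabicyclo[4.2.1]nonan-2-yl (1S,4R)-camphanate F3. Baeyer–Villiger oxidation gives (1S,6S,7S)-3-oxo-2,10-dioxabicyclo[5.2.1]decan-6-yl (1S,4R)-camphanate F4. Allylation with 9 and TMSOTf gives, through trimethylsilyl (4S)-4-[(1S,4R)-camphanoyloxy]-4-[(2S,5S)-5-(prop-2-en-1-yl)oxolan-2-yl]butanoate F5, the acid (4S)-4-[(1S,4R)-camphanoyloxy]-4-[(2S,5S)-5-(prop-2-en-1-yl)oxolan-2-yl]butanoic acid F6. Saponification and lactonisation as in step 8 remove the auxiliary and return 12 and then 13.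

Step 7. Facial selectivity in the attack on the C10 oxocarbenium ion may be poor, giving cis and trans oxolanes that cannot be interconverted. The fallback sets out from 8 and comes back at 13, and closes the oxolane last by a method with reliable trans selectivity. Lactone acetal 8 is saponified with LiOH in THF/H2O to (4S)-4-hydroxy-4-[(2S)-5-hydroxyoxolan-2-yl]butanoic acid F7 (as its lithium salt). The dried salt is methylenated with excess Ph3P=CH2 (from Ph3PCH3Br and KOt-Bu, THF, 0 °C → rt) to (4S,5S)-4,5-dihydroxynon-8-enoic acid F8, which lactonises on acidification to (5S)-5-[(1S)-1-hydroxypent-4-en-1-yl]oxolan-2-one F9. Cobalt-catalysed aerobic oxidative cyclisation of this bishomoallylic alcohol (Mukaiyama type; Co(modp)2, which is bis[1-(morpholinocarbonyl)-4,4-dimethylpentane-1,3-dionato]cobalt, O2, t-BuOOH, i-PrOH, 55 °C) should give the trans oxolane (5S)-5-[(2S,5S)-5-(hydroxymethyl)oxolan-2-yl]oxolan-2-one F10. Triflation (Tf2O, 2,6-lutidine, −78 °C) gives [(2S,5S)-5-[(2S)-5-oxooxolan-2-yl]oxolan-2-yl]methyl trifluoromethanesulfonate F11, and copper-catalysed coupling with CH2=CHMgBr (CuI cat, THF, −78 → −40 °C) installs the allyl group and returns 13.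

**Further compounds**

F1 | step 17 | methyl (2E,6R)-6-[(2-methoxypropan-2-yl)peroxy]-6-[(2S,5R)-5-[(7Z,9E)-tetradeca-7,9,13-trien-1-yl]oxolan-2-yl]hex-2-enoate | C=CCC/C=C/C=C\CCCCCC[C@@H]1CC[C@@H]([C@H](OOC(C)(C)OC)CC/C=C/C(=O)OC)O1
F2 | step 4 | (1S,2S,5R,6R)-5-hydroxy-9-oxabicyclo[4.2.1]nonan-2-yl (1S,4R)-camphanate | CC1(C)[C@@]2(C)CC[C@]1(C(=O)O[C@H]3CC[C@@H](O)[C@H]4CC[C@@H]3O4)OC2=O
F3 | step 4 | (1S,2S,6R)-5-oxo-9-oxabicyclo[4.2.1]nonan-2-yl (1S,4R)-camphanate | CC1(C)[C@@]2(C)CC[C@]1(C(=O)O[C@H]3CCC(=O)[C@H]4CC[C@@H]3O4)OC2=O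
F4 | step 4 | (1S,6S,7S)-3-oxo-2,10-dioxabicyclo[5.2.1]decan-6-yl (1S,4R)-camphanate | CC1(C)[C@@]2(C)CC[C@]1(C(=O)O[C@H]3CCC(=O)O[C@H]4CC[C@@H]3O4)OC2=O
F5 | step 4 | trimethylsilyl (4S)-4-[(1S,4R)-camphanoyloxy]-4-[(2S,5S)-5-(prop-2-en-1-yl)oxolan-2-yl]butanoate | CC1(C)[C@@]2(C)CC[C@]1(C(=O)O[C@@H](CCC(=O)O[Si](C)(C)C)[C@@H]3CC[C@@H](CC=C)O3)OC2=O
F6 | step 4 | (4S)-4-[(1S,4R)-camphanoyloxy]-4-[(2S,5S)-5-(prop-2-en-1-yl)oxolan-2-yl]butanoic acid | CC1(C)[C@@]2(C)CC[C@]1(C(=O)O[C@@H](CCC(=O)O)[C@@H]3CC[C@@H](CC=C)O3)OC2=O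
F7 | step 7 | (4S)-4-hydroxy-4-[(2S)-5-hydroxyoxolan-2-yl]butanoic acid | OC1CC[C@@H]([C@@H](O)CCC(=O)O)O1
F8 | step 7 | (4S,5S)-4,5-dihydroxynon-8-enoic acid | C=CCC[C@H](O)[C@@H](O)CCC(=O)O
F9 | step 7 | (5S)-5-[(1S)-1-hydroxypent-4-en-1-yl]oxolan-2-one | C=CCC[C@H](O)[C@@H]1CCC(=O)O1
F10 | step 7 | (5S)-5-[(2S,5S)-5-(hydroxymethyl)oxolan-2-yl]oxolan-2-one | OC[C@@H]1CC[C@@H]([C@@H]2CCC(=O)O2)O1
F11 | step 7 | [(2S,5S)-5-[(2S)-5-oxooxolan-2-yl]oxolan-2-yl]methyl trifluoromethanesulfonate | FC(F)(F)S(=O)(=O)OC[C@@H]1CC[C@@H]([C@@H]2CCC(=O)O2)O1
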